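To whoever takes the bench after me: the flask I leave is the delta flask, and its readings stop at 30 min.

common to all: starting material 0.080 M; free catalyst 0.88 mM
- delta: partner 0.24 M; the very flask that is asked about, followed so far
- alpha: partner 0.36 M; run made earlier
- flask: partner 0.240 M; time 30 min

- delta (time / min: target / %, starting material / %): 2.00: 34.0, 65.8; 6.00: 60.6, 26.2; 10.0: 57.8, 9.0; 15.0: 47.2, 2.1; 25.0: 31.5, 0; 30.0: 24.5, 0
- alpha (time / min: target / %, starting material / %): 1.00: 17.8, 79.6; 2.00: 33.5, 64.2; 3.00: 45.2, 51.7; 4.00: 52.1, 39.2; 5.00: 56.5, 33.3; 6.00: 60.6, 23.4

(scatter of a reading: 1 percentage point)

- dawn: at 30 min take out 90 % of the by-product then present, then wait 10 min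
- midnight: at 30 min add free catalyst, 100 % of the amount charged, then wait 10 min
- summer: change nothing and wait 10 min more
- noon: at 30 min add partner, 50.0 % of the amount charged, then wait 10 min

- what is added takes up no volume worth counting
- the analysis behind the earlier runs scatters by 1 percentage point, standard deviation

1. target, in percent of the starting material first charged, at 30 min
2. what to do for the largest gain in target; "none" if nothing gains more than 2 percentage points (dawn / midnight / summer / noon / none)
3. target present, in percent of the starting material first charged, after midnight
4. target present, in percent of the starting material first charged, after noon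

In the delta flask the starting material, the limiting reagent, reads 0 % at 30.0 min, below the target, so I expect no more making. Control changed hands earlier. Between 6.00 min and 10.0 min starting material falls 17 percentage points while target slips 2.8 points. Between 10.0 min and 15.0 min target drops 11 points, more than the 6.9 points starting material gives up.

Since then I follow one number, the growth per minute of one over the target share. Read from 15.0 min to 30.0 min, this fading rate is 0.131 min⁻¹. A straight line here means a second-order loss, so I scale the rate with the charge. Traced back, the line meets the full charge at 6.45 min.

I commit to 24.5 % now and 18.5 % after 10 min. Don't add partner: alpha, with more partner, reads 60.6 % at 6.00 min, like delta's 60.6 %. Alpha and delta held free catalyst at the same 0.88 mM, so they do not test it. I leave it out for another reason: the starting material it would work on reads 0 % at 30.0 min, less than the 24.5 % of target. Stopping the loss outright keeps target where it stands, so my choice is none.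

The forecast gives 25 %, 18.5 % after midnight, 19 % after noon and none, saying “By 30 min it is gone, so no more target can form”.

The delta flask gives 25.8 %, 19.5 % after midnight and 19.5 % after noon, and the answer is none.

    partner + free catalyst → catalyst intermediate A (k = 1440 M⁻¹ min⁻¹)
    starting material + catalyst intermediate A ⇌ catalyst intermediate B (K = 30.0 M⁻¹, k = 340 M⁻¹ min⁻¹)
    catalyst intermediate B → by-product + catalyst intermediate C (k = 625 min⁻¹)
    catalyst intermediate C → free catalyst + target (k = 74.9 min⁻¹)
    2 catalyst intermediate C → spent catalyst (k = 41.8 M⁻¹ min⁻¹)
    target + by-product → side product (k = 1.57 M⁻¹ min⁻¹)

Taking out by-product still changes target by −0.69 points, against −6.3 points for waiting, so neither reaches 2 points. From 25.8 %, the fading rate gives 19.3 % after 10 min, and waiting gives 19.5 %. The neighbour charged with 0.020 M of starting material has a scaled rate of 0.0327 min⁻¹. Counted from 6.45 min, that gives 56.5 % at 30 min, and this neighbour holds 56.6 %.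

(Readings and results come from a simulation with constants of no real substance.)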